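## Structural features

The target is a 1-benzofuran-2,6-dione. A five-membered enol lactone (ring A: O1, C2, C3, C3a, C7a) is fused along C3a–C7a to a six-membered cross-conjugated ring B (C3a, C4, C5, C6, C7, C7a). The C3=C3a double bond is exocyclic to ring B and para to the C6 carbonyl, so the core is a para-quinone methide. It is conjugated with the lactone carbonyl, the 4-hydroxyphenyl group on C3 and the C5 methoxy group. Every carbon of both rings is substituted (aryl on C3, phenyl on C4 and C7, oxygen on C5, C6 and C7a). There is no stereocentre, so no neighbouring stereocentres have to be related, and the problems are regiochemical and chemoselective only. The fragile groups are the lactone and the C5 methyl enol ether (a vinylogous ester) toward hydroxide and alkoxide, the quinone methide toward reductants and soft nucleophiles at C3, and the free phenol, which is conjugated with the methide and therefore acidic. The real difficulty is to place three contiguous, differently functionalised oxygens (C5 methoxy, C6 carbonyl, C7a lactone oxygen) on a hexasubstituted ring crowded by the C3 aryl and C4 phenyl groups, and to methylate one acidic hydroxyl while the other ends up free. The key step uses the fact that C5 and C6 are an ortho-dioxygenated pair flanked by the C4 and C7 phenyl groups. Once ring A is removed by cutting C3–C3a and O1–C7a, ring B is the mirror-symmetric 3,6-diphenyl-1,2-benzoquinone, whose only two unsubstituted carbons (the future C3a and C7a) are equivalent and are the β-carbons of its two enone units.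

## Logic of the disconnections

**18 ⇒ 17.** The bond cut is the O–C(CH3)3 bond of an aryl tert-butyl ether placed on the phenol oxygen. The phenol is conjugated with the methide and would compete with the C5 enol for a methylating agent, so it must be capped until the methyl group is in place. A benzyl ether was considered and rejected, because its hydrogenolysis would also reduce the methide and cost a re-oxidation. A tert-butyl ether leaves with acid alone, so the end game needs no redox step. The demand on the forward step is an anhydrous acidolysis, without a reducing scavenger, that spares the lactone, the C5 enol ether and the methide.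

**17 ⇒ 16.** The bond cut is O–CH3 at C5. In 16 the C5 hydroxyl is the only free hydroxyl, and the para relation of the methide to C6 already decides which of the two ring-B oxygens is a carbonyl. The methyl ether therefore need not be carried through any oxidation. The forward step must alkylate the oxygen terminus of a delocalised anion under a base mild enough for the lactone.

**16 ⇒ 5 + 10.** The bonds cut are C3–C3a and O1–C7a, and a carboxyl group is put back on C3. This removes ring A and two skeletal bonds and leaves a symmetric precursor 5, so no regiochemical choice exists, and an arylmalonic acid 10 that supplies C3, C2 and O1. The forward step must remove six electrons in three stages (through 11, 13 and the oxidation of 15), and must make 10 react through carbon. For that the medium is kept mildly acidic, so that the monoanion of 10, which still has an enolisable C–H, predominates over the dianion. A divided cell keeps the reducible product away from the cathode.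

**5 ⇒ 4.** The bonds cut are the two O–CH3 bonds. A free catechol would bind boron and palladium and would be air-oxidised under basic cross-coupling conditions, so it is carried as its dimethyl ether. The forward step is an exhaustive Lewis-acid demethylation, and 5 must then be handled under inert gas.

**4 ⇒ 1 + 2 (through 3).** The bonds cut are the two aryl–aryl bonds. They are identical, so one operation makes both and leads back to two catalogue compounds. The forward coupling must run to completion so that no 3 remains.

**10 ⇒ 8 (through 9).** The bonds cut are the two acyl C–O(ethyl) bonds. The free diacid loses carbon dioxide easily, so it is stored as the diester and released immediately before use. The forward step is a cold hydrolysis with cold acidification.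

**8 ⇒ 6 + 7.** The bond cut is the aryl–C(α) bond. This leads back to a malonic ester and a catalogue aryl bromide that already carries the acid-labile cap. The bromide 6 is electron-rich, and copper catalysis of this bond is dependable only for aryl iodides, so the forward step uses zerovalent palladium with a bulky trialkylphosphine.

## Other disconnections considered

**Alternative 1:** The cut is the C3a–C7a bond of ring B, which is built from a four-membered ring. The forward key step is thermolysis of cyclobutenone A1 in toluene: 4π ring opening to a dienylketene, 6π closure of the ketene carbon onto the vinyl terminus, and tautomerisation to phenol A2.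
- In favour: the thermal ring expansion of 4-alkenylcyclobutenones is a well-established reaction type and needs no reagent, so on precedent this alternative is better than the chosen plan. The C5 methyl ether is in place from the start and is distinct from the isopropyl-capped C6 oxygen, so the methylation selectivity question never arises; on that point it is at least the equal of the chosen plan.
- Against: A1 needs several steps from a squaric ester (two organometallic additions, a hydrolysis, O-methylation of a tertiary alkoxide). A2 contains no atom of ring A. C3, C2 and the aryl group would still have to be attached at the single free CH, which is flanked by a phenyl group, for example by condensation with an arylglyoxylic or mandelic acid derivative. The isopropyl ether then has to be cleaved selectively and the arene oxidised to the methide.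
- Comparison: the key step closes ring B and no lactone bond, whereas the chosen step closes ring A on a preformed ring B and sets the final oxidation level in the same operation. The alternative should need roughly ten or more steps against seven.

**Alternative 2:** The cuts are the C4–phenyl and C7–phenyl bonds. The forward key step is two Suzuki–Miyaura couplings of dibromide A3 with 2 (Pd(PPh3)4, CsF, dioxane) to give A4.
- In favour: the bond type is the same reliable one that the chosen plan makes in step 1, so the two plans are equal on reaction type. Late introduction of the aryl groups would be better if analogues with other aryl groups were wanted.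
- Against: in A3 the C4–Br bond is a vinylogous acyl bromide open to addition–elimination by fluoride or hydroxide. The quinone methide is an oxidant and acceptor that can consume phosphine, zerovalent palladium or the boronic acid, and the aryl acetate is labile to fluoride and base. C4 is also hindered by the C3 aryl group. A3 itself still has to be made, by a route no shorter than the chosen one. The acetate must finally be removed in the presence of the lactone and the enol ether.
- Comparison: the chosen plan performs the same couplings on a robust dimethoxyarene, where none of these side reactions exist, and is shorter by at least two steps.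

**Alternative 3:** The cuts are C3–C3a, C2–C3 and C2–O1. The forward key step is an acid-catalysed three-component reaction of triol A5, aldehyde A7 and isocyanide A8. The aldehyde condenses at the free CH to an ortho-quinone methide, the isocyanide adds in a (4+1) sense, and tautomerisation gives aminofuran A6.
- In favour: the reaction type is known for electron-rich phenols, so on precedent it is better than the chosen key step. It needs no electrochemical equipment. O1 is already on the ring, so no oxidative C–O bond formation is required. Regiochemistry is equal to the chosen plan, since A5 has only one free CH.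
- Against: A5 is an air-sensitive hydroxyhydroquinone that would itself be made from 5 in about three more steps (oxidation, acetoxylation, hydrolysis). A6 has nitrogen where the lactone carbonyl oxygen is needed and is two oxidation levels too low, so oxidation and hydrolysis of an N-tert-butyl imino lactone must follow. 2-Aminofurans are sensitive compounds.
- Comparison: the precursor of the chosen key step is an intermediate of this alternative, so the alternative cannot be shorter; it should be about four steps longer.

Key step: step 5

Remark on the chemistry: 1 and 6 are taken to be catalogue compounds; the target has no stereocentre, and the C3 stereocentre of the transient intermediates 14 and 15 is racemic.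

## Route

Step 1
Reactants: 1 1,4-dibromo-2,3-dimethoxybenzene; 2 phenylboronic acid
Product: 4 2',3'-dimethoxy-1,1':4',1''-terphenyl, via 4-bromo-2,3-dimethoxy-1,1'-biphenyl 3 (not isolated)
Conditions: 2 (2.4 equiv), Pd(PPh3)4 (3 mol%), K2CO3, toluene–EtOH–H2O, 85 °C
Reagents that add atoms: none
Why: Two-fold Suzuki–Miyaura coupling; both aryl C–Br bonds react in turn through 3, and the methyl ethers keep the catechol oxygens from binding boron or palladium.

Step 2
Reactants: 4 2',3'-dimethoxy-1,1':4',1''-terphenyl
Product: 5 3,6-diphenylbenzene-1,2-diol
Conditions: BBr3 (3 equiv), CH2Cl2, −78 °C to rt; then H2O, 0 °C, under N2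
Reagents that add atoms: none
Why: Lewis-acid cleavage of aryl methyl ethers: BBr3 binds each methoxy oxygen and bromide removes the methyl group; the terphenyl skeleton is inert and aqueous work-up frees the catechol.

Step 3
Reactants: 6 1-bromo-4-tert-butoxybenzene; 7 diethyl propanedioate
Product: 8 diethyl 2-(4-tert-butoxyphenyl)propanedioate
Conditions: Pd(OAc)2 (2 mol%), P(t-Bu)3·HBF4 (4 mol%), K3PO4, toluene, 80 °C
Reagents that add atoms: none
Why: Palladium-catalysed α-arylation of a malonate: the bulky electron-rich phosphine lets zerovalent palladium insert into the electron-rich aryl bromide, and reductive elimination from the arylpalladium malonate forms the aryl–C bond. The product rests as its hindered enolate and should not react twice; the tert-butyl ether is inert to phosphate base.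

Step 4
Reactants: 8 diethyl 2-(4-tert-butoxyphenyl)propanedioate
Product: 10 2-(4-tert-butoxyphenyl)propanedioic acid, via dilithium 2-(4-tert-butoxyphenyl)propanedioate 9 (not isolated)
Conditions: LiOH (4 equiv), THF–H2O, 0 °C to rt; then 1 M HCl to pH 2, 0 °C, EtOAc, evaporation below 30 °C
Reagents that add atoms: lithium hydroxide, [Li+].[OH-] (supplies the lithium of 9 and one oxygen of each carboxyl group of 10)
Why: Ester saponification by acyl substitution with hydroxide, then cold acidification; the low temperature throughout keeps the arylmalonic acid from losing carbon dioxide, and the aryl tert-butyl ether survives brief contact with cold dilute acid.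

Step 5
Reactants: 5 3,6-diphenylbenzene-1,2-diol; 10 2-(4-tert-butoxyphenyl)propanedioic acid
Product: 16 3-(4-tert-butoxyphenyl)-5-hydroxy-4,7-diphenyl-1-benzofuran-2,6-dione, via ortho-quinone 11 (not isolated), via C-adduct catechol 12 (not isolated), via C-adduct ortho-quinone 13 (not isolated), via lactone acid 14 (not isolated), via leuco lactone 15 (not isolated)
Conditions: graphite anode, Pt cathode, divided cell, constant potential at the first anodic wave of 5 (expected near +0.5 V vs Ag/AgCl, ca. 6 F/mol), 10 (1.5 equiv), 0.2 M NaOAc–AcOH buffer (pH 4.5)/MeCN 1:1, N2, 15–20 °C
Reagents that add atoms: none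
Why: Proposed new method: the closest known reaction type is the anodic coupling of catechols with 1,3-dicarbonyl carbon acids, in which Michael addition to the electrogenerated ortho-quinone, re-oxidation and ring closure through oxygen give benzofurans, together with the oxidative lactonisation of catechols that carry a carboxylic acid side chain; new here are a malonic acid as the carbon acid and a carboxylate as the ring-closing oxygen. Mechanism: 5 is oxidised by two electrons to the symmetric quinone 11, and the hydrogen malonate of 10, which should dominate near pH 4.5 and still has an enolisable C–H (the dianion formed in a neutral buffer is not a useful carbon acid), adds through its ene-diolate carbon to one β-carbon of 11 to give catechol 12 after tautomerisation. 12 is oxidised at the same potential to 13, in which a carboxylate oxygen adds to the last unsubstituted ring carbon, an oxa-Michael closure of ring A in the 5-exo-trig mode that gives 14. 14 loses carbon dioxide because the C3 carbanion is a lactone enolate flanked by two arenes, and catechol 15 is oxidised a third time with loss of the C3 proton to the para-quinone methide 16. No stereocentre remains: C3 is stereogenic only in racemic 14 and 15 and becomes trigonal in 16. The step needs carbon and not oxygen attack on 11, which the soft, doubly stabilised benzylic carbon and the reversibility of carboxylate addition should secure; it needs no regiocontrol, because the two free carbons of 11 are equivalent and only one is left in 13. Over-reaction is blocked because every ring carbon of 16 is substituted, and the position of the methide leaves the C5 hydroxyl, not a C6 hydroxyl, free.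

Step 6
Reactants: 16 3-(4-tert-butoxyphenyl)-5-hydroxy-4,7-diphenyl-1-benzofuran-2,6-dione
Product: 17 3-(4-tert-butoxyphenyl)-5-methoxy-4,7-diphenyl-1-benzofuran-2,6-dione
Conditions: Me2SO4 (1.3 equiv), K2CO3 (2 equiv), acetone, rt
Reagents that add atoms: dimethyl sulfate, COS(=O)(=O)OC
Why: O-Alkylation of a vinylogous acid: the C5 hydroxyl is the only acidic proton of 16, and the hard electrophile should attack the oxygen terminus of the delocalised anion because the carbon termini C3 and C4 are fully substituted and shielded by aryl groups. The methide fixes C6 as the carbonyl, so the methyl group can only end up on the C5 oxygen.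

Step 7
Reactants: 17 3-(4-tert-butoxyphenyl)-5-methoxy-4,7-diphenyl-1-benzofuran-2,6-dione
Product: 18 3-(4-hydroxyphenyl)-5-methoxy-4,7-diphenyl-1-benzofuran-2,6-dione
Conditions: TFA–CH2Cl2 (1:4), 0 °C to rt
Reagents that add atoms: none
Why: Acidolysis of an aryl tert-butyl ether with loss of the tert-butyl cation as isobutene; the lactone, the methyl enol ether and the quinone methide should tolerate anhydrous acid, and no reductant is present, so the oxidation level of the chromophore is untouched.

## Compound list

1 | 1,4-dibromo-2,3-dimethoxybenzene | COc1c(Br)ccc(Br)c1OC | starting material
2 | phenylboronic acid | OB(O)c1ccccc1 | starting material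
3 | 4-bromo-2,3-dimethoxy-1,1'-biphenyl | COc1c(Br)ccc(-c2ccccc2)c1OC | intermediate (not isolated)
4 | 2',3'-dimethoxy-1,1':4',1''-terphenyl | COc1c(-c2ccccc2)ccc(-c2ccccc2)c1OC | intermediate
5 | 3,6-diphenylbenzene-1,2-diol | Oc1c(O)c(-c2ccccc2)ccc1-c1ccccc1 | intermediate
6 | 1-bromo-4-tert-butoxybenzene | CC(C)(C)Oc1ccc(Br)cc1 | starting material
7 | diethyl propanedioate (diethyl malonate) | CCOC(=O)CC(=O)OCC | starting material
8 | diethyl 2-(4-tert-butoxyphenyl)propanedioate | CCOC(=O)C(C(=O)OCC)c1ccc(OC(C)(C)C)cc1 | intermediate
9 | dilithium 2-(4-tert-butoxyphenyl)propanedioate | [Li+].[Li+].[O-]C(=O)C(C([O-])=O)c1ccc(OC(C)(C)C)cc1 | intermediate (not isolated)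
10 | 2-(4-tert-butoxyphenyl)propanedioic acid | OC(=O)C(C(=O)O)c1ccc(OC(C)(C)C)cc1 | intermediate
11 | 3,6-diphenylcyclohexa-3,5-diene-1,2-dione | O=C1C(=O)C(c2ccccc2)=CC=C1c1ccccc1 | intermediate (not isolated)
12 | 2-(4-tert-butoxyphenyl)-2-(3,4-dihydroxy-2,5-diphenylphenyl)propanedioic acid | OC(=O)C(C(=O)O)(c1ccc(OC(C)(C)C)cc1)c1cc(-c2ccccc2)c(O)c(O)c1-c1ccccc1 | intermediate (not isolated)
13 | 2-(4-tert-butoxyphenyl)-2-(3,4-dioxo-2,5-diphenylcyclohexa-1,5-dien-1-yl)propanedioic acid | OC(=O)C(C(=O)O)(c1ccc(OC(C)(C)C)cc1)C1=C(c2ccccc2)C(=O)C(=O)C(c2ccccc2)=C1 | intermediate (not isolated)
14 | 3-(4-tert-butoxyphenyl)-5,6-dihydroxy-2-oxo-4,7-diphenyl-2,3-dihydro-1-benzofuran-3-carboxylic acid (racemic) | OC(=O)C1(c2ccc(OC(C)(C)C)cc2)C(=O)Oc2c(-c3ccccc3)c(O)c(O)c(-c3ccccc3)c21 | intermediate (not isolated)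
15 | 3-(4-tert-butoxyphenyl)-5,6-dihydroxy-4,7-diphenyl-1-benzofuran-2(3H)-one (racemic) | O=C1Oc2c(-c3ccccc3)c(O)c(O)c(-c3ccccc3)c2C1c1ccc(OC(C)(C)C)cc1 | intermediate (not isolated)
16 | 3-(4-tert-butoxyphenyl)-5-hydroxy-4,7-diphenyl-1-benzofuran-2,6-dione | OC1=C(c2ccccc2)C2=C(c3ccc(OC(C)(C)C)cc3)C(=O)OC2=C(c2ccccc2)C1=O | intermediate
17 | 3-(4-tert-butoxyphenyl)-5-methoxy-4,7-diphenyl-1-benzofuran-2,6-dione | COC1=C(c2ccccc2)C2=C(c3ccc(OC(C)(C)C)cc3)C(=O)OC2=C(c2ccccc2)C1=O | intermediate
18 | 3-(4-hydroxyphenyl)-5-methoxy-4,7-diphenyl-1-benzofuran-2,6-dione | COC1=C(c2ccccc2)C2=C(c3ccc(O)cc3)C(=O)OC2=C(c2ccccc2)C1=O | target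

## Step count and least certain steps

Total step count: 7. Longest linear sequence: 5 steps (1, 2, 5, 6, 7, or 3, 4, 5, 6, 7).

**Step 5 (key step, the proposed new method).** The most likely failure is slow carbon–carbon bond formation. The crowded benzylic carbon of 10 has to attack next to a phenyl-bearing carbon, and it competes with decay of the electrogenerated quinone 11 (hydration, self-coupling) and with slow decarboxylation of 10 in the buffer. Attack through a carboxylate oxygen would be unproductive but reversible.

The fallback uses known chemistry, a Perkin-type condensation of a dihydroxyquinone with an arylacetic acid. It sets out from 10 and returns at 16. Gentle warming of 10 in toluene should give 2-(4-tert-butoxyphenyl)acetic acid F1 by decarboxylation. Separately, purchased 2,5-diphenyl-1,4-benzoquinone would be brominated (Br2, AcOH) to 2,5-dibromo-3,6-diphenylcyclohexa-2,5-diene-1,4-dione F2 and hydrolysed (NaOH, aqueous MeOH, then acid) to 2,5-dihydroxy-3,6-diphenylcyclohexa-2,5-diene-1,4-dione F3. Heating F3 with one equivalent of F1 in Ac2O/Et3N at about 80 °C should acylate one hydroxyl and condense the activated methylene with the neighbouring quinone carbonyl. The butenolide ring closes and the other hydroxyl is acetylated, giving 3-(4-tert-butoxyphenyl)-2,6-dioxo-4,7-diphenyl-2,6-dihydro-1-benzofuran-5-yl acetate F4. Mild cleavage of this very labile enol acetate (NaHCO3, aqueous THF) would give 16. No redox step is needed, because F3 already has the oxidation level of 16.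

**Step 6.** What may go wrong is alkylation at another terminus of the delocalised anion (C3 or the lactone carbonyl oxygen), or opening of the lactone by carbonate and adventitious water.

The fallback replaces alkylation of the anion by acid-catalysed enol etherification, the way hydroxyquinones are converted into methoxyquinones. It sets out from 16 and returns at 18. Warming 16 in MeOH with HC(OMe)3 and HCl should exchange the C5 hydroxyl for methoxyl by addition–elimination at C5, which cannot alkylate carbon. The same acid should remove the tert-butyl group, so 17 and step 7 are bypassed; any 17 that remains is put through step 7. This fallback makes no new compound (F0).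

**Step 7.** What may go wrong is re-alkylation of the electron-rich rings by the tert-butyl cation, or slow acid-promoted loss of the C5 enol ether if moisture is present. The scavengers that would normally cure the first problem (silanes, thiols) would reduce or add to the methide.

The fallback moves the deprotection to the leuco oxidation level. It sets out from 17 and returns at 18. Reduction of 17 with Na2S2O4 in aqueous THF should give 3-(4-tert-butoxyphenyl)-6-hydroxy-5-methoxy-4,7-diphenyl-1-benzofuran-2(3H)-one F5, an ordinary arene that tolerates prolonged TFA in CH2Cl2. Acidolysis would then give 6-hydroxy-3-(4-hydroxyphenyl)-5-methoxy-4,7-diphenyl-1-benzofuran-2(3H)-one F6, and dehydrogenation with one equivalent of DDQ would give 18.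

**Step 4.** What may go wrong is loss of carbon dioxide during acidification and concentration, or incomplete hydrolysis because the malonate enolate resists hydroxide.

The fallback avoids both base and acid. It sets out from 6 and returns at 10. The same palladium-catalysed arylation (Pd(OAc)2, P(t-Bu)3·HBF4, K3PO4, toluene) with purchased dibenzyl malonate should give dibenzyl 2-(4-tert-butoxyphenyl)propanedioate F7. Hydrogenolysis (H2, Pd/C, EtOAc, rt) would release 10 under neutral conditions, and the filtered solution would be used directly in step 5.

## Further compounds

F1 | step 5 | 2-(4-tert-butoxyphenyl)acetic acid | CC(C)(C)Oc1ccc(CC(=O)O)cc1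
F2 | step 5 | 2,5-dibromo-3,6-diphenylcyclohexa-2,5-diene-1,4-dione | O=C1C(Br)=C(c2ccccc2)C(=O)C(Br)=C1c1ccccc1
F3 | step 5 | 2,5-dihydroxy-3,6-diphenylcyclohexa-2,5-diene-1,4-dione (polyporic acid) | O=C1C(O)=C(c2ccccc2)C(=O)C(O)=C1c1ccccc1
F4 | step 5 | 3-(4-tert-butoxyphenyl)-2,6-dioxo-4,7-diphenyl-2,6-dihydro-1-benzofuran-5-yl acetate | CC(=O)OC1=C(c2ccccc2)C2=C(c3ccc(OC(C)(C)C)cc3)C(=O)OC2=C(c2ccccc2)C1=O
F0 | step 6 | none | none
F5 | step 7 | 3-(4-tert-butoxyphenyl)-6-hydroxy-5-methoxy-4,7-diphenyl-1-benzofuran-2(3H)-one (racemic) | COc1c(O)c(-c2ccccc2)c2OC(=O)C(c3ccc(OC(C)(C)C)cc3)c2c1-c1ccccc1
F6 | step 7 | 6-hydroxy-3-(4-hydroxyphenyl)-5-methoxy-4,7-diphenyl-1-benzofuran-2(3H)-one (racemic) | COc1c(O)c(-c2ccccc2)c2OC(=O)C(c3ccc(O)cc3)c2c1-c1ccccc1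
F7 | step 4 | dibenzyl 2-(4-tert-butoxyphenyl)propanedioate | CC(C)(C)Oc1ccc(C(C(=O)OCc2ccccc2)C(=O)OCc2ccccc2)cc1
A1 | alternative 1 | 4-methoxy-2-phenyl-4-(1-phenylethenyl)-3-(propan-2-yloxy)cyclobut-2-en-1-one (racemic) | COC1(C(=C)c2ccccc2)C(OC(C)C)=C(c2ccccc2)C1=O
A2 | alternative 1 | 4-methoxy-2,5-diphenyl-3-(propan-2-yloxy)phenol | COc1c(OC(C)C)c(-c2ccccc2)c(O)cc1-c1ccccc1
A3 | alternative 2 | 4-(4,7-dibromo-5-methoxy-2,6-dioxo-2,6-dihydro-1-benzofuran-3-yl)phenyl acetate | COC1=C(Br)C2=C(c3ccc(OC(C)=O)cc3)C(=O)OC2=C(Br)C1=O
A4 | alternative 2 | 4-(5-methoxy-2,6-dioxo-4,7-diphenyl-2,6-dihydro-1-benzofuran-3-yl)phenyl acetate | COC1=C(c2ccccc2)C2=C(c3ccc(OC(C)=O)cc3)C(=O)OC2=C(c2ccccc2)C1=O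
A5 | alternative 3 | 3,6-diphenylbenzene-1,2,4-triol | Oc1cc(-c2ccccc2)c(O)c(O)c1-c1ccccc1
A6 | alternative 3 | 3-[4-(benzyloxy)phenyl]-2-(tert-butylamino)-4,7-diphenyl-1-benzofuran-5,6-diol | CC(C)(C)Nc1oc2c(-c3ccccc3)c(O)c(O)c(-c3ccccc3)c2c1-c1ccc(OCc2ccccc2)cc1
A7 | alternative 3 | 4-(benzyloxy)benzaldehyde | O=Cc1ccc(OCc2ccccc2)cc1
A8 | alternative 3 | tert-butyl isocyanide (2-isocyano-2-methylpropane) | [C-]#[N+]C(C)(C)C
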